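# Total synthesis proposal for CNP0344673.1: ring-closing alkyne metathesis at C4–C5

## Analysis of the target

The target is a cembranoid: a 14-membered carbocycle (C1–C14) bridged between C1 and C12 by the unit C15(=C17H2)–C16(=O)–O. This bridge forms a seven-membered α-methylene lactone that shares C1, C14, C13 and C12 with the large ring. Cembrane numbering is used throughout: C1 is the ring CH bearing C15, C3 carries the acetate, C4(C18)=C5 and C7=C8(C19) are the two trisubstituted olefins, C11 is the free carbinol and C12 the quaternary carbon with methyl C20 and the lactone oxygen.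

There are four stereocentres, (1S,3R,11R,12S). C11 and C12 are vicinal and have the relative configuration that a syn-dihydroxylation of a Z olefin, or an anti addition to an E olefin, would give. C1 is 1,3 to C3 and 1,4 to C12, so in an open chain the C1/C3 pair and the C11/C12 pair cannot control each other. The C4=C5 olefin is E (C3 trans to C6). Remark on the structure: C7=C8 is read from the SMILES as Z, with the ring carbons C6 and C9 cis and C19 trans to C6.

Sensitive groups are the α-methylene lactone (Michael and radical acceptor), the allylic acetate at C3, the doubly allylic C6 methylene, and the C11 hydroxyl next to the tertiary lactone oxygen, which could translactonise. The difficulty is to close a 14-membered ring while fixing two trisubstituted olefin geometries in a skipped diene, and to esterify a hindered tertiary alcohol. The strategy rests on the C3 carbinol beside C4(Me)=C5: an E-2-methyl allylic alcohol is the product of a hydroxyl-directed trans-hydrometalation and methylation of a propargylic alcohol, so the ring can be closed as a cycloalkyne at C4≡C5, where no olefin geometry is at stake.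

## Retrosynthetic reasoning

**38 ⇐ 37 ⇐ 36 (O–Si at C11, O–acetyl at C3).** The C11 hydroxyl stays silylated to the end, so that it can neither take the acetyl group nor attack the lactone. Desilylation of 37 is the last step and acetylation of 36 comes just before it.

**36 ⇐ 35 ⇐ 34 ⇐ 33 (C4–C18 and C5–H).** The E olefin with its methyl group is cut back to the alkyne of 34. Trans-hydrostannation directed by the free C3 hydroxyl puts tin on C4 and hydrogen on C5 from opposite faces (35), and a methyl Stille coupling replaces tin with retention. An olefination at C4 or C5 would have left an E/Z question inside the macrocycle; here the geometry follows from the mechanism. The C3 hydroxyl must be free, so the triethylsilyl group of 33 is removed first.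

**33 ⇐ 32 (C4≡C5, key disconnection).** The 14-membered ring is opened at the triple bond to the diyne 32 with two methyl-capped alkynes. This is the only ring bond whose formation creates neither a stereocentre nor an olefin geometry and which tolerates the lactone, the acrylate and the Z olefin. The forward reaction must close the ring against oligomerisation.

**32 ⇐ 25 + 30 (C8–C9).** The sp3–sp2 bond next to the Z olefin is cut so that the C7=C8 geometry is brought in ready-made with the vinyl iodide 30 and transferred with retention. The sp3 partner comes from the terminal vinyl group of lactone 25 by hydroboration. The lactone is made before this step, because conjugation removes the C15=C17 olefin from competition for the borane.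

**30 ⇐ 29 ⇐ 28 ⇐ 26 (C5–C6, C8–I).** The iodo-enyne is cut at the allylic C5–C6 bond into an allylic bromide and a propynyl nucleophile. The Z-iodoalkene 28 comes from but-2-yn-1-ol 26 by hydroxyl-directed trans-hydroalumination and iodination, which fixes the Z geometry.

**25 ⇐ 23 ⇐ 21 ⇐ 20 (C16–O ester, C16 oxidation level).** The lactone is cut at the ester bond to hydroxy acid 23, with C11 already silylated so that only the C12 hydroxyl can lactonise. The acid comes from allylic alcohol 21, unmasked from the PMB ether 20. Failure of this lactonisation would be cheap at this early stage.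

**20 ⇐ 19 ⇐ 17 ⇐ 16 (C9–C10, C11–O, C12–O).** Addition of a C11 nucleophile to a C12 methyl ketone is rejected, because an acyclic methyl ketone four bonds from the nearest stereocentre offers no facial control. C12 is therefore made from an olefin face. Vinyl diol 19 is traced to the epoxy alcohol 17 by a Payne rearrangement (inversion at C11, retention at C12) with one-carbon ylide homologation, and 17 to the E-allylic alcohol 16 by Sharpless epoxidation. Reagent control sets both centres and the anti relationship follows from E geometry plus one inversion.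

**16 ⇐ 13 ⇐ 11 (C12–C20, C10–C11).** The E-trisubstituted allylic alcohol is cut to the terminal alkyne 13 by syn methylalumination and one-carbon trapping, which gives the E isomer only. The alkyne comes from the methyl ketone 11; a direct olefination of 11 would give E/Z mixtures.

**11 ⇐ 10 ⇐ 9 ⇐ 8 ⇐ 7 (C3–C4, C3 configuration).** The propargylic silyl ether is cut at C3–C4 to the aldehyde of 7 and a propynyl nucleophile. The configuration at C3 is set by catalyst-controlled reduction of ynone 9 rather than by the addition itself, because the neighbouring C1 centre gives no useful 1,3-induction.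

**7 ⇐ 5 ⇐ 4 ⇐ 1 (ring C=C, C16–O).** Keto aldehyde 7 is the product of oxidative cleavage of the ring olefin of (S)-limonene 1, which supplies C1 with the correct configuration and C2, C3, C11–C17. The C16 oxygen is introduced first, by allylic metalation of 1, and carried as a PMB ether.

## Alternatives that were turned down

**Alternative 1:** Disconnection of the lactone at C1–C15, made together with cleavage of a temporary C13–O bond. The forward key step is a thermal [3,3] (Claisen) ring expansion in which an exocyclic ketene acetal carbon bonds to C1 and a five-membered ring grows to the unsaturated seven-membered lactone A1.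
- For: the lactone is formed without acylating the tertiary C12 hydroxyl, C1 is set by chirality transfer, and C11/C12 are installed on a small fragment. On the ester bond it is stronger than the chosen route.
- Against: A1 lacks C17, carries a C13=C14 olefin that must be reduced, and both side chains end as protected primary alcohols. C3 with its configuration, the whole C4–C9 segment and the macrocycle are still to be built. The sense of chirality transfer depends on a chair or boat preference in a strained bicyclic transition state.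
- Comparison: the chosen route takes C1 from limonene, needs no chirality transfer, and offers a defined ring closure with control of the 4E olefin in place of the easier ester bond.

**Alternative 2:** Disconnection of the ring at C11–C12. The forward key step is a reductive coupling of a C11 aldehyde with a C12 methyl ketone at the two ends of one chain by low-valent titanium from TiCl3(DME)1.5 and zinc–copper couple, giving the cyclic diol A2.
- For: ring, C11–C12 bond and both oxygens arise in one step, and both olefins are made beforehand by acyclic methods. In convergence at the ring-closing stage it is at least equal to the chosen route.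
- Against: four diastereomers are possible and the nearest stereocentres are remote, so the configuration at C11/C12 is left to the conformation of a 14-membered transition state. Low-valent titanium can also deoxygenate the diol to the olefin and attack the allylic PMB ether at C3. A2 still needs C16 oxidation and a lactonisation that must choose the tertiary over the secondary hydroxyl.
- Comparison: the chosen route fixes C11/C12 by reagent control before ring closure and closes the ring in a step that creates no stereocentre.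

**Alternative 3:** Disconnection of the lactone at C15–C16 and C16–O, with C16 brought in as carbon monoxide. The forward key step uses Pd(PPh3)4 under carbon monoxide to turn a C15 enol triflate of the macrocycle into an acylpalladium species that the C12 hydroxyl captures, giving A3.
- For: the α-methylene lactone appears only at the end, so no Michael acceptor is carried through the synthesis, and no carboxylic acid has to be activated towards a tertiary alcohol. On both points it is stronger than the chosen route, and A3 is three steps from the target.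
- Against: it needs a regiodefined enol triflate from a C15 methyl ketone next to the epimerisable C1 centre, inside a macrocycle with a free tertiary hydroxyl. Capture of the acylpalladium by that hindered hydroxyl in a seven-membered closure is slow. The strategy also leaves open how the 14-membered ring with its 4E and 7Z olefins is closed.
- Comparison: the chosen route answers the ring-closure question and tests the lactonisation early, on material that is cheap to remake.

Key step: step 20

Remark on the chemistry: the Sharpless epoxidation of 16 is assumed to follow the facial preference of geraniol, for which L-(+)-diethyl tartrate gives the (2S,3S)-epoxy alcohol.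

## Route

Step 1
Reactants: 1 (S)-limonene
Product: 4 2-[(1S)-4-methylcyclohex-3-en-1-yl]prop-2-en-1-ol, via allyllithium 2 (not isolated), via allylboronate 3 (not isolated)
Conditions: n-BuLi, TMEDA, hexane, rt; B(OMe)3, THF, −78 °C to rt; H2O2, NaOH aq, 0 °C
Reagents that add atoms: hydrogen peroxide, OO
Why: Allylic lithiation at the methyl group of the isopropenyl unit, borylation of the symmetric 2-substituted allyl anion and oxidative C–B cleavage install the C16 oxygen; the ring stereocentre (future C1) is not involved.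

Step 2
Reactants: 4 2-[(1S)-4-methylcyclohex-3-en-1-yl]prop-2-en-1-ol
Product: 5 1-methoxy-4-[({2-[(1S)-4-methylcyclohex-3-en-1-yl]prop-2-en-1-yl}oxy)methyl]benzene
Conditions: NaH, 4-MeOC6H4CH2Cl, Bu4NI (cat.), THF/DMF, 0 °C to rt
Reagents that add atoms: 4-methoxybenzyl chloride, COc1ccc(CCl)cc1
Why: Williamson ether synthesis; the PMB ether survives bases, organometallics and Lewis acids of the following steps and can later be removed oxidatively beside two silyl ethers.

Step 3
Reactants: 5 1-methoxy-4-[({2-[(1S)-4-methylcyclohex-3-en-1-yl]prop-2-en-1-yl}oxy)methyl]benzene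
Product: 7 (3S)-3-{3-[(4-methoxybenzyl)oxy]prop-1-en-2-yl}-6-oxoheptanal, via epoxide 6 (not isolated)
Conditions: mCPBA, NaHCO3, CH2Cl2, 0 °C; H5IO6, THF/H2O, 0 °C to rt
Reagents that add atoms: 3-chloroperbenzoic acid, OOC(=O)c1cccc(Cl)c1; water, O
Why: Prilezhaev epoxidation takes the electron-rich trisubstituted ring olefin in preference to the 1,1-disubstituted olefin deactivated by its allylic oxygen, and periodic acid cleaves the epoxide through the diol to the keto aldehyde (glycol cleavage).

Step 4
Reactants: 7 (3S)-3-{3-[(4-methoxybenzyl)oxy]prop-1-en-2-yl}-6-oxoheptanal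
Product: 8 (5S)-7-hydroxy-5-{3-[(4-methoxybenzyl)oxy]prop-1-en-2-yl}dec-8-yn-2-one (both C7 epimers)
Conditions: CH3C≡CMgBr (1.1 equiv), THF, −78 °C; NH4Cl aq
Reagents that add atoms: 1-propynylmagnesium bromide, CC#C[Mg]Br
Why: Grignard addition; at −78 °C the weakly basic alkynyl reagent should add to the aldehyde much faster than to the methyl ketone, and the missing control at the new carbinol is corrected by the oxidation and reduction that follow.

Step 5
Reactants: 8 (5S)-7-hydroxy-5-{3-[(4-methoxybenzyl)oxy]prop-1-en-2-yl}dec-8-yn-2-one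
Product: 9 (5S)-5-{3-[(4-methoxybenzyl)oxy]prop-1-en-2-yl}dec-8-yne-2,7-dione
Conditions: Dess–Martin periodinane, NaHCO3, CH2Cl2, 0 °C to rt
Reagents that add atoms: none
Why: Dess–Martin oxidation of the propargylic alcohol gives the ynone under neutral conditions that leave the PMB ether and the enolisable ketone alone.

Step 6
Reactants: 9 (5S)-5-{3-[(4-methoxybenzyl)oxy]prop-1-en-2-yl}dec-8-yne-2,7-dione
Product: 10 (5S,7R)-7-hydroxy-5-{3-[(4-methoxybenzyl)oxy]prop-1-en-2-yl}dec-8-yn-2-one
Conditions: Ru[(R,R)-TsNCHPhCHPhNH](η6-p-cymene) (2 mol%), i-PrOH, rt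
Reagents that add atoms: none
Why: Noyori asymmetric transfer hydrogenation; alkynyl ketones are reduced fast and dialkyl ketones hardly at all, and the (R,R) catalyst, with the alkynyl group in the place an aryl group takes, should give the (R)-propargylic alcohol (future C3) under catalyst control.

Step 7
Reactants: 10 (5S,7R)-7-hydroxy-5-{3-[(4-methoxybenzyl)oxy]prop-1-en-2-yl}dec-8-yn-2-one
Product: 11 (5S,7R)-5-{3-[(4-methoxybenzyl)oxy]prop-1-en-2-yl}-7-[(triethylsilyl)oxy]dec-8-yn-2-one
Conditions: Et3SiCl, imidazole, DMAP (cat.), CH2Cl2, 0 °C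
Reagents that add atoms: chlorotriethylsilane, CC[Si](Cl)(CC)CC
Why: Silylation of the secondary alcohol; the triethylsilyl ether can later be cleaved beside the tert-butyldimethylsilyl ether at C11.

Step 8
Reactants: 11 (5S,7R)-5-{3-[(4-methoxybenzyl)oxy]prop-1-en-2-yl}-7-[(triethylsilyl)oxy]dec-8-yn-2-one
Product: 13 (5S,7R)-5-{3-[(4-methoxybenzyl)oxy]prop-1-en-2-yl}-7-[(triethylsilyl)oxy]deca-1,8-diyne, via enol phosphate 12 (not isolated)
Conditions: LiN(i-Pr)2, THF, −78 °C; ClP(O)(OEt)2, −78 °C to rt; LiN(i-Pr)2 (2.3 equiv), −78 to 0 °C; NH4Cl aq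
Reagents that add atoms: none
Why: Conversion of a methyl ketone into a terminal alkyne: kinetic deprotonation at the methyl group, O-phosphorylation and base-induced elimination of the enol phosphate; the old methyl carbon becomes C11 and the carbonyl carbon C12.

Step 9
Reactants: 13 (5S,7R)-5-{3-[(4-methoxybenzyl)oxy]prop-1-en-2-yl}-7-[(triethylsilyl)oxy]deca-1,8-diyne
Product: 16 (2E,6S,8R)-6-{3-[(4-methoxybenzyl)oxy]prop-1-en-2-yl}-3-methyl-8-[(triethylsilyl)oxy]undec-2-en-9-yn-1-ol, via alkenylalane 14 (not isolated), via lithium alanate 15 (not isolated)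
Conditions: Me3Al, Cp2ZrCl2 (25 mol%), CH2Cl2, 0 °C to rt; n-BuLi, THF, −78 °C; (CH2O)n, −78 °C to rt
Reagents that add atoms: trimethylaluminium, C[Al](C)C; formaldehyde (as paraformaldehyde), C=O
Why: Negishi zirconium-catalysed methylalumination adds methyl and aluminium syn across the terminal alkyne with methyl on the internal carbon, and the alanate reacts with formaldehyde with retention, so the E-allylic alcohol forms as a single isomer; terminal alkynes react far faster than the internal, silyloxy-flanked one.

Step 10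
Reactants: 16 (2E,6S,8R)-6-{3-[(4-methoxybenzyl)oxy]prop-1-en-2-yl}-3-methyl-8-[(triethylsilyl)oxy]undec-2-en-9-yn-1-ol
Product: 17 {(2S,3S)-3-[(3S,5R)-3-{3-[(4-methoxybenzyl)oxy]prop-1-en-2-yl}-5-[(triethylsilyl)oxy]oct-6-yn-1-yl]-3-methyloxiran-2-yl}methanol
Conditions: Ti(Oi-Pr)4 (10 mol%), L-(+)-diethyl tartrate (12 mol%), t-BuOOH, MS 4 Å, CH2Cl2, −20 °C
Reagents that add atoms: tert-butyl hydroperoxide, CC(C)(C)OO
Why: Sharpless asymmetric epoxidation acts only on the allylic alcohol and sets C11 and C12 under reagent control; L-(+)-tartrate gives the (2S,3S)-oxirane for this geraniol-type substitution pattern and the remote centres have no say.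

Step 11
Reactants: 17 {(2S,3S)-3-[(3S,5R)-3-{3-[(4-methoxybenzyl)oxy]prop-1-en-2-yl}-5-[(triethylsilyl)oxy]oct-6-yn-1-yl]-3-methyloxiran-2-yl}methanol
Product: 19 (3R,4S,7S,9R)-7-{3-[(4-methoxybenzyl)oxy]prop-1-en-2-yl}-4-methyl-9-[(triethylsilyl)oxy]dodec-1-en-10-yne-3,4-diol, via terminal epoxide 18 (not isolated)
Conditions: Me3SI (5 equiv), n-BuLi (4.8 equiv), THF, −10 °C to rt
Reagents that add atoms: trimethylsulfonium iodide, C[S+](C)C.[I-]
Why: Payne rearrangement: the C10 alkoxide opens the oxirane at C11 with inversion while its oxygen stays on C12 with retention; the ylide then opens the terminal epoxide at CH2 and the adduct eliminates dimethyl sulfide (one-carbon homologation of an epoxide to an allylic alcohol). This turns the (11S,12S)-oxirane into the (11R,12S)-diol and adds C9.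

Step 12
Reactants: 19 (3R,4S,7S,9R)-7-{3-[(4-methoxybenzyl)oxy]prop-1-en-2-yl}-4-methyl-9-[(triethylsilyl)oxy]dodec-1-en-10-yne-3,4-diol
Product: 20 (3R,4S,7S,9R)-3-[(tert-butyldimethylsilyl)oxy]-7-{3-[(4-methoxybenzyl)oxy]prop-1-en-2-yl}-4-methyl-9-[(triethylsilyl)oxy]dodec-1-en-10-yn-4-ol
Conditions: t-BuMe2SiOTf (1.05 equiv), 2,6-lutidine, CH2Cl2, −78 °C
Reagents that add atoms: tert-butyldimethylsilyl trifluoromethanesulfonate, CC(C)(C)[Si](C)(C)OS(=O)(=O)C(F)(F)F
Why: Selective silylation: at −78 °C the secondary hydroxyl reacts and the tertiary one does not, which leaves the C12 hydroxyl as the only nucleophile for the lactonisation.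

Step 13
Reactants: 20 (3R,4S,7S,9R)-3-[(tert-butyldimethylsilyl)oxy]-7-{3-[(4-methoxybenzyl)oxy]prop-1-en-2-yl}-4-methyl-9-[(triethylsilyl)oxy]dodec-1-en-10-yn-4-ol
Product: 21 (3R,4S,7S,9R)-3-[(tert-butyldimethylsilyl)oxy]-7-(3-hydroxyprop-1-en-2-yl)-4-methyl-9-[(triethylsilyl)oxy]dodec-1-en-10-yn-4-ol
Conditions: DDQ, CH2Cl2/pH 7 buffer, 0 °C
Reagents that add atoms: none
Why: Oxidative cleavage of the PMB ether by hydride abstraction and hydrolysis; silyl ethers, alkyne and olefins are inert under these buffered conditions.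

Step 14
Reactants: 21 (3R,4S,7S,9R)-3-[(tert-butyldimethylsilyl)oxy]-7-(3-hydroxyprop-1-en-2-yl)-4-methyl-9-[(triethylsilyl)oxy]dodec-1-en-10-yn-4-ol
Product: 23 2-[(4R,6S,9S,10R)-10-[(tert-butyldimethylsilyl)oxy]-9-hydroxy-9-methyl-4-[(triethylsilyl)oxy]dodec-11-en-2-yn-6-yl]prop-2-enoic acid, via enal 22 (not isolated)
Conditions: MnO2, CH2Cl2, rt; NaClO2, NaH2PO4, 2-methyl-2-butene, t-BuOH/H2O, 0 °C
Reagents that add atoms: sodium chlorite, [Na+].[O-]Cl=O
Why: MnO2 oxidises only the primary allylic alcohol and the Pinnick oxidation takes the 2-substituted acrolein to the acrylic acid, with the hypochlorite scavenger protecting the olefins and the alkyne.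

Step 15
Reactants: 23 2-[(4R,6S,9S,10R)-10-[(tert-butyldimethylsilyl)oxy]-9-hydroxy-9-methyl-4-[(triethylsilyl)oxy]dodec-11-en-2-yn-6-yl]prop-2-enoic acid
Product: 25 (4S,7S)-7-{(1R)-1-[(tert-butyldimethylsilyl)oxy]prop-2-en-1-yl}-7-methyl-3-methylidene-4-{(2R)-2-[(triethylsilyl)oxy]pent-3-yn-1-yl}oxepan-2-one, via mixed anhydride 24 (not isolated)
Conditions: 2,4,6-Cl3C6H2COCl, Et3N, THF, rt; DMAP, toluene, 80 °C
Reagents that add atoms: none
Why: Yamaguchi lactonisation: the acylpyridinium formed from the mixed anhydride is attacked by the only free hydroxyl, the tertiary one at C12, in a seven-membered closure that does not touch any stereocentre; the acid has no α-hydrogen, so neither ketene formation nor epimerisation can occur.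

Step 16
Reactants: 26 but-2-yn-1-ol
Product: 28 (2Z)-3-iodobut-2-en-1-ol, via cyclic aluminate 27 (not isolated)
Conditions: NaAlH2(OCH2CH2OCH3)2 (Red-Al), THF, 0 °C to rt; I2, −78 to 0 °C
Reagents that add atoms: iodine, II
Why: Hydroxyl-directed trans-hydroalumination puts aluminium on C3 cis to the carbinol carbon inside a five-membered aluminate, and iodinolysis with retention gives the Z-iodoalkene.

Step 17
Reactants: 28 (2Z)-3-iodobut-2-en-1-ol
Product: 29 (2Z)-1-bromo-3-iodobut-2-ene
Conditions: CBr4, PPh3, CH2Cl2, 0 °C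
Reagents that add atoms: carbon tetrabromide, BrC(Br)(Br)Br
Why: Appel reaction at the primary allylic alcohol under neutral conditions, without allylic transposition or loss of olefin geometry.

Step 18
Reactants: 29 (2Z)-1-bromo-3-iodobut-2-ene
Product: 30 (2Z)-2-iodohept-2-en-5-yne
Conditions: CH3C≡CMgBr, CuBr·SMe2 (10 mol%), THF, −20 °C to rt
Reagents that add atoms: 1-propynylmagnesium bromide, CC#C[Mg]Br
Why: Copper-catalysed coupling of an alkynyl Grignard reagent with an allylic bromide; SN2 attack at the primary carbon is favoured because the SN2′ site is the fully substituted, iodine-bearing carbon, and the vinyl iodide is inert at this temperature.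

Step 19
Reactants: 25 (4S,7S)-7-{(1R)-1-[(tert-butyldimethylsilyl)oxy]prop-2-en-1-yl}-7-methyl-3-methylidene-4-{(2R)-2-[(triethylsilyl)oxy]pent-3-yn-1-yl}oxepan-2-one; 30 (2Z)-2-iodohept-2-en-5-yne
Product: 32 (4S,7S)-7-{(1R,4Z)-1-[(tert-butyldimethylsilyl)oxy]-4-methylnon-4-en-7-yn-1-yl}-7-methyl-3-methylidene-4-{(2R)-2-[(triethylsilyl)oxy]pent-3-yn-1-yl}oxepan-2-one, via alkylborane 31 (not isolated)
Conditions: 9-BBN, THF, rt; then 30, Pd(dppf)Cl2 (5 mol%), AsPh3, Cs2CO3, DMF/H2O, rt
Reagents that add atoms: none
Why: B-alkyl Suzuki–Miyaura coupling: 9-BBN adds to the monosubstituted vinyl group at its terminus (C9) faster than to the conjugated, electron-poor methylidene of the lactone or to the internal alkyne, and the alkenyl iodide couples with retention, so C9 ends up cis to C6.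

Step 20
Reactants: 32 (4S,7S)-7-{(1R,4Z)-1-[(tert-butyldimethylsilyl)oxy]-4-methylnon-4-en-7-yn-1-yl}-7-methyl-3-methylidene-4-{(2R)-2-[(triethylsilyl)oxy]pent-3-yn-1-yl}oxepan-2-one
Product: 33 (1S,3R,7Z,11R,12S)-11-[(tert-butyldimethylsilyl)oxy]-3-[(triethylsilyl)oxy]cembra-7,15(17)-dien-4-yn-16,12-olide
Conditions: Mo(≡CC6H4-4-OMe)(OSiPh3)3 (10 mol%), MS 5 Å, toluene (2 mM), 80 °C
Reagents that add atoms: none
Why: The molybdenum alkylidyne adds to one methyl-capped alkyne in a [2+2] step to give a molybdenacyclobutadiene, which cycloreverts with loss of the capping unit and leaves the chain bound to the metal as a new alkylidyne; this adds to the second alkyne of the same molecule and a second cycloreversion releases the cycloalkyne and the catalyst. The closest known reaction type is ring-closing alkyne metathesis of methyl-capped diynes to macrocyclic cycloalkynes with triarylsilanolate molybdenum alkylidynes, which tolerates esters, acrylates, silyl ethers and olefins. The 14-membered carbocycle is closed end to end at C4≡C5 by this intramolecular metathesis, and no stereocentre is created. Chemoselectivity for the two alkynes over the C7=C8 olefin, the methylidene group and the carbonyl is inherent, because alkylidynes do not engage olefins, so the Z geometry at C7=C8 is not at risk. Ring closure must win over acyclic diyne oligomerisation: high dilution, reversibility and irreversible uptake of 2-butyne by molecular sieves 5 Å drive the system to the monomeric ring. The seven-membered lactone and the Z olefin act as two turn elements that bring C4 and C5 together, and a 14-membered ring holds the linear C3–C4≡C5–C6 unit without strain. Initiation is expected at the unhindered C5 alkyne; the propargylic silyl ether slows the C4 alkyne but does not bind the metal.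

Step 21
Reactants: 33 (1S,3R,7Z,11R,12S)-11-[(tert-butyldimethylsilyl)oxy]-3-[(triethylsilyl)oxy]cembra-7,15(17)-dien-4-yn-16,12-olide
Product: 34 (1S,3R,7Z,11R,12S)-11-[(tert-butyldimethylsilyl)oxy]-3-hydroxycembra-7,15(17)-dien-4-yn-16,12-olide
Conditions: PPTS, MeOH/CH2Cl2, 0 °C
Reagents that add atoms: none
Why: Acid-catalysed methanolysis removes the less hindered triethylsilyl ether and leaves the tert-butyldimethylsilyl ether next to the quaternary carbon; the acrylate does not add methanol under acidic conditions.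

Step 22
Reactants: 34 (1S,3R,7Z,11R,12S)-11-[(tert-butyldimethylsilyl)oxy]-3-hydroxycembra-7,15(17)-dien-4-yn-16,12-olide
Product: 35 (1S,3R,4Z,7Z,11R,12S)-11-[(tert-butyldimethylsilyl)oxy]-3-hydroxy-4-(tributylstannyl)-18-norcembra-4,7,15(17)-trien-16,12-olide
Conditions: [Cp*RuCl]4 (2.5 mol%), Bu3SnH, CH2Cl2, rt
Reagents that add atoms: tributyltin hydride, CCCC[SnH](CCCC)CCCC
Why: Ruthenium-catalysed trans-hydrostannation: hydrogen bonding of the propargylic hydroxyl to the chloride ligand steers tin to the proximal carbon C4, and hydrogen and tin add from opposite faces, so C3 and C6 end up trans; the pathway is not radical and leaves the acrylate and the olefin alone.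

Step 23
Reactants: 35 (1S,3R,4Z,7Z,11R,12S)-11-[(tert-butyldimethylsilyl)oxy]-3-hydroxy-4-(tributylstannyl)-18-norcembra-4,7,15(17)-trien-16,12-olide
Product: 36 (1S,3R,4E,7Z,11R,12S)-11-[(tert-butyldimethylsilyl)oxy]-3-hydroxycembra-4,7,15(17)-trien-16,12-olide
Conditions: MeI, Pd(PPh3)4 (5 mol%), Cu(O2C-2-thienyl) (CuTC, 1.5 equiv), [NBu4][Ph2PO2], DMF, rt
Reagents that add atoms: iodomethane, CI
Why: Methyl Stille coupling with copper-assisted tin-to-palladium transfer and a phosphinate tin scavenger replaces tin by methyl with retention, which gives the 4E olefin and C18; the free hydroxyl is tolerated.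

Step 24
Reactants: 36 (1S,3R,4E,7Z,11R,12S)-11-[(tert-butyldimethylsilyl)oxy]-3-hydroxycembra-4,7,15(17)-trien-16,12-olide
Product: 37 (1S,3R,4E,7Z,11R,12S)-3-acetoxy-11-[(tert-butyldimethylsilyl)oxy]cembra-4,7,15(17)-trien-16,12-olide
Conditions: Ac2O, pyridine, DMAP (cat.), CH2Cl2, 0 °C to rt
Reagents that add atoms: acetic anhydride, CC(=O)OC(C)=O
Why: Acetylation of the only free hydroxyl, the secondary allylic one at C3; C11 is still silylated.

Step 25
Reactants: 37 (1S,3R,4E,7Z,11R,12S)-3-acetoxy-11-[(tert-butyldimethylsilyl)oxy]cembra-4,7,15(17)-trien-16,12-olide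
Product: 38 (1S,3R,4E,7Z,11R,12S)-3-acetoxy-11-hydroxycembra-4,7,15(17)-trien-16,12-olide (target, CNP0344673.1)
Conditions: HF·pyridine, pyridine, THF, 0 °C to rt
Reagents that add atoms: none
Why: Fluoride-mediated desilylation under buffered, weakly acidic conditions frees the C11 hydroxyl without acetate migration, conjugate addition to the lactone or ionisation of the allylic acetate.

## Compound list

1 | (S)-limonene, (4S)-1-methyl-4-(prop-1-en-2-yl)cyclohex-1-ene | CC1=CC[C@@H](C(C)=C)CC1 | starting material
2 | {2-[(1S)-4-methylcyclohex-3-en-1-yl]prop-2-en-1-yl}lithium | CC1=CC[C@@H](C(=C)C[Li])CC1 | intermediate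
3 | dimethyl {2-[(1S)-4-methylcyclohex-3-en-1-yl]prop-2-en-1-yl}boronate | CC1=CC[C@@H](C(=C)CB(OC)OC)CC1 | intermediate
4 | 2-[(1S)-4-methylcyclohex-3-en-1-yl]prop-2-en-1-ol | CC1=CC[C@@H](C(=C)CO)CC1 | intermediate
5 | 1-methoxy-4-[({2-[(1S)-4-methylcyclohex-3-en-1-yl]prop-2-en-1-yl}oxy)methyl]benzene | CC1=CC[C@@H](C(=C)COCc2ccc(OC)cc2)CC1 | intermediate
6 | (4S)-4-{3-[(4-methoxybenzyl)oxy]prop-1-en-2-yl}-1-methyl-7-oxabicyclo[4.1.0]heptane, mixture of epoxide diastereomers | CC12OC1C[C@@H](C(=C)COCc3ccc(OC)cc3)CC2 | intermediate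
7 | (3S)-3-{3-[(4-methoxybenzyl)oxy]prop-1-en-2-yl}-6-oxoheptanal | CC(=O)CC[C@@H](CC=O)C(=C)COCc1ccc(OC)cc1 | intermediate
8 | (5S)-7-hydroxy-5-{3-[(4-methoxybenzyl)oxy]prop-1-en-2-yl}dec-8-yn-2-one, both C7 epimers | CC(=O)CC[C@@H](CC(O)C#CC)C(=C)COCc1ccc(OC)cc1 | intermediate
9 | (5S)-5-{3-[(4-methoxybenzyl)oxy]prop-1-en-2-yl}dec-8-yne-2,7-dione | CC(=O)CC[C@@H](CC(=O)C#CC)C(=C)COCc1ccc(OC)cc1 | intermediate
10 | (5S,7R)-7-hydroxy-5-{3-[(4-methoxybenzyl)oxy]prop-1-en-2-yl}dec-8-yn-2-one | CC(=O)CC[C@@H](C[C@@H](O)C#CC)C(=C)COCc1ccc(OC)cc1 | intermediate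
11 | (5S,7R)-5-{3-[(4-methoxybenzyl)oxy]prop-1-en-2-yl}-7-[(triethylsilyl)oxy]dec-8-yn-2-one | CC(=O)CC[C@@H](C[C@@H](O[Si](CC)(CC)CC)C#CC)C(=C)COCc1ccc(OC)cc1 | intermediate
12 | diethyl (5S,7R)-5-{3-[(4-methoxybenzyl)oxy]prop-1-en-2-yl}-7-[(triethylsilyl)oxy]dec-1-en-8-yn-2-yl phosphate | C=C(OP(=O)(OCC)OCC)CC[C@@H](C[C@@H](O[Si](CC)(CC)CC)C#CC)C(=C)COCc1ccc(OC)cc1 | intermediate
13 | (5S,7R)-5-{3-[(4-methoxybenzyl)oxy]prop-1-en-2-yl}-7-[(triethylsilyl)oxy]deca-1,8-diyne | C#CCC[C@@H](C[C@@H](O[Si](CC)(CC)CC)C#CC)C(=C)COCc1ccc(OC)cc1 | intermediate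
14 | [(1E,5S,7R)-5-{3-[(4-methoxybenzyl)oxy]prop-1-en-2-yl}-2-methyl-7-[(triethylsilyl)oxy]dec-1-en-8-yn-1-yl]dimethylalane | C[Al](C)/C=C(\C)CC[C@@H](C[C@@H](O[Si](CC)(CC)CC)C#CC)C(=C)COCc1ccc(OC)cc1 | intermediate
15 | lithium butyl(dimethyl)[(1E,5S,7R)-5-{3-[(4-methoxybenzyl)oxy]prop-1-en-2-yl}-2-methyl-7-[(triethylsilyl)oxy]dec-1-en-8-yn-1-yl]aluminate | [Li+].CCCC[Al-](C)(C)/C=C(\C)CC[C@@H](C[C@@H](O[Si](CC)(CC)CC)C#CC)C(=C)COCc1ccc(OC)cc1 | intermediate
16 | (2E,6S,8R)-6-{3-[(4-methoxybenzyl)oxy]prop-1-en-2-yl}-3-methyl-8-[(triethylsilyl)oxy]undec-2-en-9-yn-1-ol | OC/C=C(\C)CC[C@@H](C[C@@H](O[Si](CC)(CC)CC)C#CC)C(=C)COCc1ccc(OC)cc1 | intermediate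
17 | {(2S,3S)-3-[(3S,5R)-3-{3-[(4-methoxybenzyl)oxy]prop-1-en-2-yl}-5-[(triethylsilyl)oxy]oct-6-yn-1-yl]-3-methyloxiran-2-yl}methanol | OC[C@@H]1O[C@@]1(C)CC[C@@H](C[C@@H](O[Si](CC)(CC)CC)C#CC)C(=C)COCc2ccc(OC)cc2 | intermediate
18 | (2S,5S,7R)-5-{3-[(4-methoxybenzyl)oxy]prop-1-en-2-yl}-2-[(2R)-oxiran-2-yl]-7-[(triethylsilyl)oxy]dec-8-yn-2-ol | C1O[C@H]1[C@@](C)(O)CC[C@@H](C[C@@H](O[Si](CC)(CC)CC)C#CC)C(=C)COCc2ccc(OC)cc2 | intermediate
19 | (3R,4S,7S,9R)-7-{3-[(4-methoxybenzyl)oxy]prop-1-en-2-yl}-4-methyl-9-[(triethylsilyl)oxy]dodec-1-en-10-yne-3,4-diol | C=C[C@@H](O)[C@@](C)(O)CC[C@@H](C[C@@H](O[Si](CC)(CC)CC)C#CC)C(=C)COCc1ccc(OC)cc1 | intermediate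
20 | (3R,4S,7S,9R)-3-[(tert-butyldimethylsilyl)oxy]-7-{3-[(4-methoxybenzyl)oxy]prop-1-en-2-yl}-4-methyl-9-[(triethylsilyl)oxy]dodec-1-en-10-yn-4-ol | C=C[C@@H](O[Si](C)(C)C(C)(C)C)[C@@](C)(O)CC[C@@H](C[C@@H](O[Si](CC)(CC)CC)C#CC)C(=C)COCc1ccc(OC)cc1 | intermediate
21 | (3R,4S,7S,9R)-3-[(tert-butyldimethylsilyl)oxy]-7-(3-hydroxyprop-1-en-2-yl)-4-methyl-9-[(triethylsilyl)oxy]dodec-1-en-10-yn-4-ol | C=C[C@@H](O[Si](C)(C)C(C)(C)C)[C@@](C)(O)CC[C@@H](C[C@@H](O[Si](CC)(CC)CC)C#CC)C(=C)CO | intermediate
22 | 2-[(4R,6S,9S,10R)-10-[(tert-butyldimethylsilyl)oxy]-9-hydroxy-9-methyl-4-[(triethylsilyl)oxy]dodec-11-en-2-yn-6-yl]prop-2-enal | C=C[C@@H](O[Si](C)(C)C(C)(C)C)[C@@](C)(O)CC[C@@H](C[C@@H](O[Si](CC)(CC)CC)C#CC)C(=C)C=O | intermediate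
23 | 2-[(4R,6S,9S,10R)-10-[(tert-butyldimethylsilyl)oxy]-9-hydroxy-9-methyl-4-[(triethylsilyl)oxy]dodec-11-en-2-yn-6-yl]prop-2-enoic acid | C=C[C@@H](O[Si](C)(C)C(C)(C)C)[C@@](C)(O)CC[C@@H](C[C@@H](O[Si](CC)(CC)CC)C#CC)C(=C)C(=O)O | intermediate
24 | mixed anhydride of acid 23 with 2,4,6-trichlorobenzoic acid | C=C[C@@H](O[Si](C)(C)C(C)(C)C)[C@@](C)(O)CC[C@@H](C[C@@H](O[Si](CC)(CC)CC)C#CC)C(=C)C(=O)OC(=O)c1c(Cl)cc(Cl)cc1Cl | intermediate
25 | (4S,7S)-7-{(1R)-1-[(tert-butyldimethylsilyl)oxy]prop-2-en-1-yl}-7-methyl-3-methylidene-4-{(2R)-2-[(triethylsilyl)oxy]pent-3-yn-1-yl}oxepan-2-one | C=C[C@@H](O[Si](C)(C)C(C)(C)C)[C@]1(C)CC[C@@H](C[C@@H](O[Si](CC)(CC)CC)C#CC)C(=C)C(=O)O1 | intermediate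
26 | but-2-yn-1-ol | CC#CCO | starting material
27 | sodium 2,2-bis(2-methoxyethoxy)-3-methyl-2,5-dihydro-1,2-oxaaluminol-2-uide | CC1=CCO[Al-]1(OCCOC)OCCOC.[Na+] | intermediate
28 | (2Z)-3-iodobut-2-en-1-ol | C/C(I)=C/CO | intermediate
29 | (2Z)-1-bromo-3-iodobut-2-ene | C/C(I)=C/CBr | intermediate
30 | (2Z)-2-iodohept-2-en-5-yne | C/C(I)=C/CC#CC | intermediate
31 | B-alkyl-9-borabicyclo[3.3.1]nonane from hydroboration of the vinyl group of 25 (boron on C9) | C(C[C@@H](O[Si](C)(C)C(C)(C)C)[C@]3(C)CC[C@@H](C[C@@H](O[Si](CC)(CC)CC)C#CC)C(=C)C(=O)O3)B1C2CCCC1CCC2 | intermediate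
32 | (4S,7S)-7-{(1R,4Z)-1-[(tert-butyldimethylsilyl)oxy]-4-methylnon-4-en-7-yn-1-yl}-7-methyl-3-methylidene-4-{(2R)-2-[(triethylsilyl)oxy]pent-3-yn-1-yl}oxepan-2-one | CC#CC/C=C(/C)CC[C@@H](O[Si](C)(C)C(C)(C)C)[C@]1(C)CC[C@@H](C[C@@H](O[Si](CC)(CC)CC)C#CC)C(=C)C(=O)O1 | intermediate
33 | (1S,3R,7Z,11R,12S)-11-[(tert-butyldimethylsilyl)oxy]-3-[(triethylsilyl)oxy]cembra-7,15(17)-dien-4-yn-16,12-olide | C=C1C(=O)O[C@@]2(C)CC[C@H]1C[C@@H](O[Si](CC)(CC)CC)C#CC/C=C(/C)CC[C@H]2O[Si](C)(C)C(C)(C)C | intermediate
34 | (1S,3R,7Z,11R,12S)-11-[(tert-butyldimethylsilyl)oxy]-3-hydroxycembra-7,15(17)-dien-4-yn-16,12-olide | C=C1C(=O)O[C@@]2(C)CC[C@H]1C[C@@H](O)C#CC/C=C(/C)CC[C@H]2O[Si](C)(C)C(C)(C)C | intermediate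
35 | (1S,3R,4Z,7Z,11R,12S)-11-[(tert-butyldimethylsilyl)oxy]-3-hydroxy-4-(tributylstannyl)-18-norcembra-4,7,15(17)-trien-16,12-olide | C=C1C(=O)O[C@@]2(C)CC[C@H]1C[C@@H](O)/C([Sn](CCCC)(CCCC)CCCC)=C/C/C=C(/C)CC[C@H]2O[Si](C)(C)C(C)(C)C | intermediate
36 | (1S,3R,4E,7Z,11R,12S)-11-[(tert-butyldimethylsilyl)oxy]-3-hydroxycembra-4,7,15(17)-trien-16,12-olide | C=C1C(=O)O[C@@]2(C)CC[C@H]1C[C@@H](O)/C(C)=C/C/C=C(/C)CC[C@H]2O[Si](C)(C)C(C)(C)C | intermediate
37 | (1S,3R,4E,7Z,11R,12S)-3-acetoxy-11-[(tert-butyldimethylsilyl)oxy]cembra-4,7,15(17)-trien-16,12-olide | C=C1C(=O)O[C@@]2(C)CC[C@H]1C[C@@H](OC(C)=O)/C(C)=C/C/C=C(/C)CC[C@H]2O[Si](C)(C)C(C)(C)C | intermediate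
38 | (1S,3R,4E,7Z,11R,12S)-3-acetoxy-11-hydroxycembra-4,7,15(17)-trien-16,12-olide (CNP0344673.1) | C=C1C(=O)O[C@@]2(C)CC[C@H]1C[C@@H](OC(C)=O)/C(C)=C/C/C=C(/C)CC[C@H]2O | target

## Step count and least certain steps

Total step count: 25. Longest linear sequence: 22 steps (steps 1–15 and 19–25); the iodo-enyne branch has 3 steps (16–18).

**Step 20 (key step).** The most likely failure is intermolecular metathesis, that is acyclic diyne oligomerisation, outrunning ring closure. The C4 alkyne sits next to the bulky triethylsilyloxy group and reacts slowly, so an alkylidyne formed at C5 may find a second molecule before its own chain end. The fallback reverses the order of the two carbon–carbon bond formations. Starting from lactone 25 and an excess of iodide 30, intermolecular alkyne cross-metathesis with the same catalyst, without dilution, would give the acyclic cross-metathesis product F1, in which C4≡C5 is already in place. Hydroboration of its vinyl group with 9-BBN would give the alkylborane F2, and an intramolecular B-alkyl Suzuki–Miyaura coupling (Pd(dppf)Cl2, AsPh3, Cs2CO3, high dilution) would close the ring at C8–C9 and return to the route at cycloalkyne 33.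

**Step 15.** The most likely failure is slow acylation of the hindered tertiary hydroxyl, so that the activated acid is used up by intermolecular ester formation or by conjugate addition of DMAP to the acrylate. The fallback makes the C12–O bond with C12 as the electrophile and sets out from allylic alcohol 16. Sharpless epoxidation with D-(−)-diethyl tartrate would give the oxirane of opposite configuration, epoxy alcohol F3. Parikh–Doering oxidation would give epoxy aldehyde F4 and Wittig methylenation vinyl epoxide F5. DDQ would free the allylic alcohol F6, and MnO2 followed by NaClO2 would lead through enal F7 to epoxy acid F8. Under acid catalysis (camphorsulfonic acid, CH2Cl2) the carboxyl group should open the oxirane at the tertiary C12 with inversion in a 7-exo mode to give hydroxy lactone F9. Silylation of its C11 hydroxyl (t-BuMe2SiOTf, 2,6-lutidine) returns to the route at lactone 25; this path also bypasses step 11.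

**Step 11.** The most likely failure is slow Payne equilibration of the lithium alkoxide in THF, so that the ylide decomposes before the terminal epoxide is formed, or silyl migration under the basic conditions. The fallback sets out from epoxy alcohol 17 and separates rearrangement and homologation. A Payne rearrangement with thiolate trapping (PhSH, NaOH, t-BuOH/H2O) would give hydroxy sulfide F10 with the same inversion at C11. S-Methylation (MeOTf, 2,6-di-tert-butylpyridine) would give sulfonium salt F11, which on treatment with excess dimethylsulfonium methylide closes to epoxide 18 and is carried on in the same flask to vinyl diol 19, where the route is rejoined.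

**Step 19.** The most likely failure is loss of chemoselectivity in the hydroboration, with 9-BBN also reducing the α-methylene lactone in a conjugate sense or adding to the alkyne, and base-induced damage to the lactone during the coupling. The fallback sets out from lactone 25, separates the two events and uses a zinc reagent. Hydroboration with the more discriminating disiamylborane and oxidation with NaBO3 would give primary alcohol F12, and I2, PPh3 and imidazole would give iodide F13. Zinc insertion (Zn, LiCl, THF) would give alkylzinc iodide F14, and a base-free Negishi coupling with 30 (Pd(PPh3)4) would return to the route at diyne 32.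

**Step 9.** The most likely failure is loss of chemoselectivity in the methylalumination, by addition to the internal alkyne or Lewis-acid attack on the propargylic silyl ether. The strong base of step 8 carries a related hazard, epimerisation at C3 through propargylic deprotonation. The fallback sets out from ketone 11 and avoids both steps. A Horner–Wadsworth–Emmons olefination ((EtO)2P(O)CH2CO2Et, NaH, THF) would give mainly the E-enoate F15. Reduction with i-Bu2AlH and chromatographic removal of the Z isomer would return to the route at allylic alcohol 16.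

## Further compounds

F1 | step 20 | acyclic cross-metathesis product of 25 and 30 with C4≡C5 formed, vinyl iodide at C8 and vinyl group at C11 | C=C[C@@H](O[Si](C)(C)C(C)(C)C)[C@]1(C)CC[C@@H](C[C@@H](O[Si](CC)(CC)CC)C#CC/C=C(/C)I)C(=C)C(=O)O1
F2 | step 20 | B-alkyl-9-borabicyclo[3.3.1]nonane from hydroboration of the vinyl group of F1 | C(C[C@@H](O[Si](C)(C)C(C)(C)C)[C@]3(C)CC[C@@H](C[C@@H](O[Si](CC)(CC)CC)C#CC/C=C(/C)I)C(=C)C(=O)O3)B1C2CCCC1CCC2
F3 | step 15 | {(2R,3R)-3-[(3S,5R)-3-{3-[(4-methoxybenzyl)oxy]prop-1-en-2-yl}-5-[(triethylsilyl)oxy]oct-6-yn-1-yl]-3-methyloxiran-2-yl}methanol | OC[C@H]1O[C@]1(C)CC[C@@H](C[C@@H](O[Si](CC)(CC)CC)C#CC)C(=C)COCc2ccc(OC)cc2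
F4 | step 15 | epoxy aldehyde from oxidation of F3, oxirane configuration unchanged | O=C[C@H]1O[C@]1(C)CC[C@@H](C[C@@H](O[Si](CC)(CC)CC)C#CC)C(=C)COCc2ccc(OC)cc2
F5 | step 15 | vinyl epoxide from methylenation of F4, oxirane configuration unchanged | C=C[C@H]1O[C@]1(C)CC[C@@H](C[C@@H](O[Si](CC)(CC)CC)C#CC)C(=C)COCc2ccc(OC)cc2
F6 | step 15 | primary allylic alcohol from PMB cleavage of F5 | C=C[C@H]1O[C@]1(C)CC[C@@H](C[C@@H](O[Si](CC)(CC)CC)C#CC)C(=C)CO
F7 | step 15 | 2-substituted acrolein from oxidation of F6 | C=C[C@H]1O[C@]1(C)CC[C@@H](C[C@@H](O[Si](CC)(CC)CC)C#CC)C(=C)C=O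
F8 | step 15 | epoxy acrylic acid from oxidation of F7 | C=C[C@H]1O[C@]1(C)CC[C@@H](C[C@@H](O[Si](CC)(CC)CC)C#CC)C(=C)C(=O)O
F9 | step 15 | (4S,7S)-7-[(1R)-1-hydroxyprop-2-en-1-yl]-7-methyl-3-methylidene-4-{(2R)-2-[(triethylsilyl)oxy]pent-3-yn-1-yl}oxepan-2-one | C=C[C@@H](O)[C@]1(C)CC[C@@H](C[C@@H](O[Si](CC)(CC)CC)C#CC)C(=C)C(=O)O1
F10 | step 11 | hydroxy sulfide, 1-phenylthio analogue of 19 with C10 as CH2SPh and the 11,12-diol configured as in 19 | C(Sc1ccccc1)[C@@H](O)[C@@](C)(O)CC[C@@H](C[C@@H](O[Si](CC)(CC)CC)C#CC)C(=C)COCc1ccc(OC)cc1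
F11 | step 11 | S-methyl S-phenyl sulfonium triflate from F10 | C[S+](c1ccccc1)C[C@@H](O)[C@@](C)(O)CC[C@@H](C[C@@H](O[Si](CC)(CC)CC)C#CC)C(=C)COCc1ccc(OC)cc1.[O-]S(=O)(=O)C(F)(F)F
F12 | step 19 | primary alcohol from hydroboration–oxidation of the vinyl group of 25 (hydroxyl on C9) | OCC[C@@H](O[Si](C)(C)C(C)(C)C)[C@]1(C)CC[C@@H](C[C@@H](O[Si](CC)(CC)CC)C#CC)C(=C)C(=O)O1
F13 | step 19 | primary iodide from F12 | ICC[C@@H](O[Si](C)(C)C(C)(C)C)[C@]1(C)CC[C@@H](C[C@@H](O[Si](CC)(CC)CC)C#CC)C(=C)C(=O)O1
F14 | step 19 | alkylzinc iodide from F13 | I[Zn]CC[C@@H](O[Si](C)(C)C(C)(C)C)[C@]1(C)CC[C@@H](C[C@@H](O[Si](CC)(CC)CC)C#CC)C(=C)C(=O)O1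
F15 | step 9 | ethyl (2E,6S,8R)-6-{3-[(4-methoxybenzyl)oxy]prop-1-en-2-yl}-3-methyl-8-[(triethylsilyl)oxy]undec-2-en-9-ynoate | CCOC(=O)/C=C(\C)CC[C@@H](C[C@@H](O[Si](CC)(CC)CC)C#CC)C(=C)COCc1ccc(OC)cc1
A1 | alternative 1 | unsaturated seven-membered lactone with C1, C11 and C12 set, C3 as silyl ether and C9 as PMB ether of two hydroxyethyl arms | O=C1C[C@H](CCO[Si](c2ccccc2)(c2ccccc2)C(C)(C)C)/C=C\[C@@](C)([C@H](O[Si](C)(C)C(C)(C)C)CCOCc2ccc(OC)cc2)O1
A2 | alternative 2 | 14-membered carbocyclic 11,12-diol with C3 as PMB ether and C16 as silyl ether | C=C(CO[Si](C)(C)C(C)(C)C)[C@@H]1C[C@@H](OCc2ccc(OC)cc2)/C(C)=C/C/C=C(/C)CC[C@@H](O)[C@@](C)(O)CC1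
A3 | alternative 3 | 3-O-triethylsilyl 11-O-tert-butyldimethylsilyl ether of the deacetyl target | C=C1C(=O)O[C@@]2(C)CC[C@H]1C[C@@H](O[Si](CC)(CC)CC)/C(C)=C/C/C=C(/C)CC[C@H]2O[Si](C)(C)C(C)(C)C
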